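**Remarks on the chemistry (assumptions)**

- The target has no stereocentre. The sp3 centres of the transient compounds 9, 15 and 20 are formed as mixtures and are lost or irrelevant. The geometry of the exocyclic double bond of 18 is left open, since both isomers are reduced to 19.
- LiN(i-Pr)2 is used as a purchased solution.

## Analysis of the target

The target 23 is a linear trimer of three fully substituted, 1,3,5-trioxygenated benzene rings joined by two methylene bridges; it has no stereocentre and no ring other than the three arenes. Ring A carries a butanoyl group, two hydroxyls, a C-methyl and one methoxyl para to the butanoyl, with the bridge ortho to that methoxyl. Ring C carries the same substituents in the other arrangement: methoxyl ortho to the butanoyl, bridge para to the methoxyl. Ring B, in the middle, has an acetyl carbon flanked by two C–OH carbons, then the two bridge-bearing carbons, and a third C–OH between them. The sensitive features are seven free phenols, three enolisable aryl ketones and, above all, the two diarylmethane bridges between electron-rich rings, which can be cleaved and re-formed (retro-Friedel–Crafts and ortho-quinone methide pathways) under strong acid or base. The difficulty is regiochemical: the outer rings are constitutional isomers, one of each must be attached to ring B, and each must carry its methoxyl on the right oxygen, which a statistical one-carbon coupling of three monomers cannot deliver. The strategy rests on ring B: its six ring carbons and the acetyl group are the chain of a 3,5,7-trioxooctanoate, in which C1 to C6 become the ring, C7 and C8 the acetyl group, and C2 and C4 bear the two arylmethyl arms. The stable cyclic form of that chain is a 4-hydroxy-6-(2-oxopropyl)-2-pyranone with the arms on C3 and C5.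

## Retrosynthetic reasoning

**23 to 22.** The aryl–acyl bond of ring C is cut first. Ring C is the fragment that must pass through two amide-base steps, and a ketone with α-hydrogens would be enolised and acylated there. In 22 the carbon in question is the only aromatic CH of the whole molecule, and ring C is the only ring without an acyl group, so the forward acylation has a single possible site.

**22 to 21.** The four phenols of the outer rings are masked as MOM ethers. They are needed because the ring C fragment meets amide bases and both fragments meet condensation conditions. They are removed before the acylation, since a Lewis acid would cleave them anyway and release one-carbon electrophiles next to a nucleophilic ring.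

**21 to 19 (through 20).** Ring B is opened at the bond between the acetyl-bearing carbon and the C–OH carbon next to the ring A arm. This is the bond a Claisen condensation makes, and cutting it turns ring B into the open-chain triketo ester 20, whose lactone form is pyranone 19. The gain is large: a hexasubstituted arene is traded for a pyranone whose C3 and C5 are ordinary carbon nucleophile positions, so each arm can be attached by its own reaction and the unsymmetrical pattern is fixed before the ring exists. The forward reaction has to open the lactone, acylate the carbon between the two ketones, and aromatise.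

**19 to 17 and 11 (through 18).** The bond between pyranone C3 and the ring A methylene is cut. C3 of a 4-hydroxy-2-pyranone is its most nucleophilic carbon, and an aldehyde with in situ reduction of the condensation product 18 is the mildest way to alkylate it once. Because this step is neutral, the ring A fragment 11 can bring its butanoyl group, and this arm is therefore put on last.

**17 to 16.** The bond between the side-chain methylene and the acetyl carbonyl is cut. The 6-methyl group of 16 is the vinylogous position of the pyranone and is the only carbon that a second equivalent of base can deprotonate. This strong-base step must come before ring A is attached.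

**16 to 15 to 14.** The lactone C–O bond and then the bond to the carboxyl carbon are cut. Diketone 14 is symmetrical about its central carbon, so carboxylation of either methyl group gives the same acid 15 and no regiochemical question arises.

**14 to 12 and 5 (through 13).** The bond between the central carbon of 12 and the ring C methylene is cut. The same condensation–reduction logic as for ring A is used, here on the simplest possible nucleophile and early in the route, where material is cheap.

**5 and 11 to 1 (and 6).** Both outer rings come from 1, and their isomerism is reduced to the order of operations. For ring C the future bridge carbon goes on first as a formyl group (3, through 2); this makes the para hydroxyl the most acidic one and directs the single O-methylation to 4, and protection gives 5. For ring A the butanoyl group from 6 goes on first (7); the same acidity argument places the methoxyl para to it (8), and the last free CH is then formylated (10, through 9) and the phenols protected (11).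

## Alternatives that were turned down

**Alternative 1:** Ring A would be the last ring made, by a thermal benzannulation of the Danheiser type. The disconnection removes four ring A carbons as the 3-tert-butoxycyclobutenone A2, which already carries the ring B–ring C part on its saturated carbon, and two as the alkyne carbons of triisopropyl(prop-1-ynyloxy)silane A3. Heating the two (about 80 to 110 °C) would open A2 to a vinylketene, add A3 across the ketene, reopen and close by 6π electrocyclisation to give phenol A1, whose new hydroxyl carbon lies between the methyl- and bridge-bearing carbons.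

- For it: the pattern of a hexasubstituted ring is dictated by the cascade, the conditions are neutral, and the three oxygens of ring A emerge chemically distinct (free hydroxyl, silyl ether, tert-butyl ether). The methoxyl can then be placed without relying on an acidity difference. On that point it is stronger than the chosen route, which depends on selective methylation in steps 2 and 5.
- Against it: it builds a peripheral ring at the end of a linear sequence and presupposes an unsymmetrical ring B–ring C dimer with a one-carbon handle, so the central problem is only moved. A2 needs C-alkylation of an alkoxycyclobutenone with a labile, electron-rich benzylic electrophile. After A1 there remain O-methylation, desilylation, tert-butyl ether cleavage, butanoylation of the free position of ring A and removal of five MOM groups.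
- Comparison: it keeps the same late Friedel–Crafts acylation as the chosen route and adds three further steps after the key step. The chosen route makes the central ring, is convergent in the two outer rings, and needs two steps after the key step.

**Alternative 2:** The three hydroxyls of ring B are disconnected as C–O bonds, back to the 2,4,6-trifluoro compound A5, in which the whole skeleton except the ring C butanoyl group is in place. Forward, a benzyloxide nucleophile in a dipolar aprotic solvent at elevated temperature would displace the three fluorides, each ortho or para to the acetyl group, and give the heptabenzyl ether A4.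

- For it: no ring has to be closed in a crowded setting, and the first fluoride displacement next to a carbonyl group is reliable. All seven benzyl groups would later fall in one neutral hydrogenolysis, which is gentler on the bridges than the acid of step 14; on that point it is stronger.
- Against it: every benzyloxy group that enters deactivates the ring for the next displacement. The acetyl group is twisted out of conjugation by its two ortho neighbours, and the fluorine between the two arms is shielded by both. The hot alkoxide also meets two enolisable ketones and two acidified, doubly benzylic CH2 groups, so the third substitution is doubtful.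
- Comparison: the step forms no carbon–carbon bond and no ring, so A5 still needs two different arylmethylations of a trifluoroarene, and the late butanoylation of ring C remains. The chosen route brings the three ring B oxygens in as carbonyl groups of the chain and fixes the ring pattern in the same step.

**Alternative 3:** This is the closest relative of the chosen plan: the same Claisen-type ring transformation, applied to ring A. Ring A is opened between the butanoyl-bearing carbon and the C–OH carbon next to the bridge. This leads back to the 4-methoxy-5-methyl-6-(2-oxopentyl)-2-pyranone A7, which carries the complete ring B–ring C part as MOM ethers on C3. The same magnesium alkoxide as in step 13 would open the lactone, the CH2 next to the butanoyl carbonyl would attack the ester, and aromatisation would give A6, the target with five MOM groups.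

- For it: the methoxyl of ring A is placed unambiguously as the enol ether of the pyranone, both butanoyl groups are already present, and only one deprotection follows. On these three points it is stronger than the chosen route.
- Against it: the ring-opened ester is a β-methoxy acrylate, a far poorer acceptor than the β-keto ester of the chosen route. It also lacks the 3-oxo group through which magnesium chelation organises the known closure, so the reaction leaves the known substrate class. A7 would have to be built by pyranone enolate chemistry on a substrate that already holds the acetyl and butanoyl ketones of rings B and C, and a differentiated ring B–ring C dimer is needed first.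
- Comparison: the chosen route keeps the closure within the 4-hydroxy-pyranone series, exposes only one ketone-free outer ring to strong base, and joins the three rings convergently. The price is the late acylation of step 15.

Key step: step 13

## Steps

Step 1
Reactants: 1 2-methylbenzene-1,3,5-triol (2,4,6-trihydroxytoluene)
Product: 3 2,4,6-trihydroxy-3-methylbenzaldehyde, via aryliminium chloride 2 (not isolated)
Conditions: POCl3 (1.1 equiv), DMF, EtOAc, 0 °C to rt; then H2O, 60 °C
Reagents that add atoms: N,N-dimethylformamide CN(C)C=O; water O
Why: Vilsmeier–Haack formylation of a highly activated arene; the two free ring positions of 1 are equivalent, so one aldehyde should form, and the iminium group of 2 deactivates the ring against a second attack until hydrolysis releases 3.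

Step 2
Reactants: 3 2,4,6-trihydroxy-3-methylbenzaldehyde
Product: 4 2,6-dihydroxy-4-methoxy-3-methylbenzaldehyde
Conditions: Me2SO4 (1.0 equiv), K2CO3 (1.0 equiv), acetone, 0 °C to rt
Reagents that add atoms: dimethyl sulfate COS(=O)(=O)OC
Why: Williamson O-methylation of the most acidic hydroxyl; the hydroxyl para to the formyl group is a vinylogous acid and is not hydrogen-bonded, so one equivalent of weak base ionises it first, and the hard sulfate electrophile should react at oxygen and not at the free ring carbon.

Step 3
Reactants: 4 2,6-dihydroxy-4-methoxy-3-methylbenzaldehyde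
Product: 5 4-methoxy-2,6-bis(methoxymethoxy)-3-methylbenzaldehyde
Conditions: NaH (2.4 equiv), MOMCl (2.5 equiv), DMF, 0 °C to rt
Reagents that add atoms: chloromethyl methyl ether COCCl
Why: Double Williamson etherification through the bis-phenoxide; NaH is chosen because hydroxyls ortho to a formyl group are hydrogen-bonded and react sluggishly with amine bases.

Step 4
Reactants: 1 2-methylbenzene-1,3,5-triol; 6 butanoyl chloride
Product: 7 1-(2,4,6-trihydroxy-3-methylphenyl)butan-1-one
Conditions: AlCl3 (3.5 equiv), PhNO2–CH2Cl2, 0 °C to 40 °C; then ice, 1 M HCl
Reagents that add atoms: none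
Why: Friedel–Crafts acylation; the two free positions of 1 are equivalent and the first acyl group, bound to aluminium, deactivates the ring towards a second acylation.

Step 5
Reactants: 7 1-(2,4,6-trihydroxy-3-methylphenyl)butan-1-one
Product: 8 1-(2,6-dihydroxy-4-methoxy-3-methylphenyl)butan-1-one
Conditions: Me2SO4 (1.0 equiv), K2CO3 (1.0 equiv), acetone, 0 °C to rt
Reagents that add atoms: dimethyl sulfate COS(=O)(=O)OC
Why: Same selective Williamson O-methylation as in step 2; the hydroxyl para to the butanoyl group is the most acidic, which places the methoxyl para to the ketone and next to the C-methyl as ring A requires.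

Step 6
Reactants: 8 1-(2,6-dihydroxy-4-methoxy-3-methylphenyl)butan-1-one
Product: 10 3-butanoyl-2,4-dihydroxy-6-methoxy-5-methylbenzaldehyde, via chloro(methoxy)methyl arene 9 (not isolated)
Conditions: Cl2CHOMe (1.5 equiv), TiCl4 (3 equiv), CH2Cl2, −10 °C to 0 °C; then ice, 1 M HCl
Reagents that add atoms: dichloromethyl methyl ether COC(Cl)Cl; water O
Why: Rieche formylation at the only remaining aromatic CH, which is ortho to a hydroxyl (delivery through the titanium phenoxide), ortho to the methoxyl and para to the other hydroxyl; it is preferred to Vilsmeier conditions, which can turn an ortho-hydroxyaryl alkyl ketone into a chromone.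

Step 7
Reactants: 10 3-butanoyl-2,4-dihydroxy-6-methoxy-5-methylbenzaldehyde
Product: 11 3-butanoyl-6-methoxy-2,4-bis(methoxymethoxy)-5-methylbenzaldehyde
Conditions: NaH (2.2 equiv), MOMCl (2.4 equiv), DMF, 0 °C to rt
Reagents that add atoms: chloromethyl methyl ether COCCl
Why: Double Williamson etherification of the two chelated phenols; the base is kept close to two equivalents so that the far less acidic butanoyl α-position is not enolised.

Step 8
Reactants: 12 pentane-2,4-dione; 5 4-methoxy-2,6-bis(methoxymethoxy)-3-methylbenzaldehyde
Product: 14 3-{[4-methoxy-2,6-bis(methoxymethoxy)-3-methylphenyl]methyl}pentane-2,4-dione, via benzylidene diketone 13 (not isolated)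
Conditions: 12 (2 equiv), L-proline (20 mol %), diethyl 1,4-dihydro-2,6-dimethylpyridine-3,5-dicarboxylate (Hantzsch ester, 1.2 equiv), EtOH, 40 °C
Reagents that add atoms: none
Why: Knoevenagel condensation followed in the same flask by conjugate transfer hydrogenation from the Hantzsch ester (organocatalytic reductive alkylation); the irreversible hydride transfer to the electron-poor alkene of 13 pulls the condensation of the hindered aldehyde forward and prevents a second Michael addition.

Step 9
Reactants: 14 3-{[4-methoxy-2,6-bis(methoxymethoxy)-3-methylphenyl]methyl}pentane-2,4-dione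
Product: 15 4-{[4-methoxy-2,6-bis(methoxymethoxy)-3-methylphenyl]methyl}-3,5-dioxohexanoic acid
Conditions: LiN(i-Pr)2 (2.2 equiv), THF, −78 °C to 0 °C; CO2 (gas), −78 °C; then cold 1 M HCl to pH 3
Reagents that add atoms: carbon dioxide O=C=O
Why: Carboxylation of a β-diketone dianion at its more basic terminal carbon; the two methyl groups of 14 are equivalent, and an amide base is used instead of an alkyllithium so that the ring C position between the methoxy and methoxymethoxy groups is not lithiated.

Step 10
Reactants: 15 4-{[4-methoxy-2,6-bis(methoxymethoxy)-3-methylphenyl]methyl}-3,5-dioxohexanoic acid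
Product: 16 4-hydroxy-5-{[4-methoxy-2,6-bis(methoxymethoxy)-3-methylphenyl]methyl}-6-methyl-2H-pyran-2-one
Conditions: 1,1'-carbonyldiimidazole (1.2 equiv), THF, 0 °C to rt; crude 15 used at once
Reagents that add atoms: none
Why: Dehydrative lactonisation; the activated carboxyl group is attacked by the enol oxygen of the δ-carbonyl to give the 4-hydroxy-2-pyranone, and the neutral conditions keep the MOM ethers and avoid decarboxylation of the β-keto acid.

Step 11
Reactants: 16 4-hydroxy-5-{[4-methoxy-2,6-bis(methoxymethoxy)-3-methylphenyl]methyl}-6-methyl-2H-pyran-2-one
Product: 17 4-hydroxy-5-{[4-methoxy-2,6-bis(methoxymethoxy)-3-methylphenyl]methyl}-6-(2-oxopropyl)-2H-pyran-2-one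
Conditions: LiN(i-Pr)2 (2.2 equiv), THF, −78 °C to −30 °C; N-methoxy-N-methylacetamide (1.2 equiv), −78 °C to 0 °C; then cold 1 M HCl to pH 4
Reagents that add atoms: N-methoxy-N-methylacetamide CC(=O)N(C)OC
Why: C-acylation of the dianion of a 4-hydroxy-6-methyl-2-pyranone at its vinylogous methyl carbon; the N-methoxy amide holds the adduct as a chelate until work-up, so the more acidic product is released only then and a second acylation is avoided.

Step 12
Reactants: 17 4-hydroxy-5-{[4-methoxy-2,6-bis(methoxymethoxy)-3-methylphenyl]methyl}-6-(2-oxopropyl)-2H-pyran-2-one; 11 3-butanoyl-6-methoxy-2,4-bis(methoxymethoxy)-5-methylbenzaldehyde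
Product: 19 3-{[3-butanoyl-6-methoxy-2,4-bis(methoxymethoxy)-5-methylphenyl]methyl}-4-hydroxy-5-{[4-methoxy-2,6-bis(methoxymethoxy)-3-methylphenyl]methyl}-6-(2-oxopropyl)-2H-pyran-2-one, via alkylidene pyrandione 18 (not isolated)
Conditions: L-proline (20 mol %), Hantzsch ester (1.2 equiv), CH2Cl2, rt
Reagents that add atoms: none
Why: Knoevenagel condensation at C3, by far the most nucleophilic carbon of the 4-hydroxy-2-pyranone, followed by transfer hydrogenation of 18 by the Hantzsch ester; the neutral conditions tolerate the butanoyl ketone of ring A and the 2-oxopropyl chain, which is why this arm is installed last.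

Step 13
Reactants: 19 3-{[3-butanoyl-6-methoxy-2,4-bis(methoxymethoxy)-5-methylphenyl]methyl}-4-hydroxy-5-{[4-methoxy-2,6-bis(methoxymethoxy)-3-methylphenyl]methyl}-6-(2-oxopropyl)-2H-pyran-2-one
Product: 21 1-[3-({3-acetyl-2,4,6-trihydroxy-5-[(4-methoxy-2,6-bis(methoxymethoxy)-3-methylphenyl)methyl]phenyl}methyl)-4-methoxy-2,6-bis(methoxymethoxy)-5-methylphenyl]butan-1-one, via ring-opened methyl triketo ester 20 (not isolated)
Conditions: Mg(OMe)2 (8 equiv), MeOH, reflux; then cold 0.5 M HCl to pH 3
Reagents that add atoms: none
Why: Magnesium-bound methoxide adds to the lactone carbonyl and the ring oxygen leaves as the enolate of the 5,7-diketone, giving the chelated triketo ester 20. The carbon between the two ketones (C6 of the chain) then attacks the ester carbonyl, methoxide is expelled and the cyclic triketone enolises to the aromatic triol; this is an intramolecular Claisen condensation, and the closest known reaction is the conversion of 4-hydroxy-6-(2-oxoalkyl)-2-pyranones into acylphloroglucinols by magnesium alkoxides. Ring B closes in the 6-exo-trig mode, an enolate carbon attacking an ester carbonyl that lies outside the new ring. No stereocentre is formed, and the two stereocentres of 20 vanish on aromatisation. The step needs C-acylation at C6 to win over aldol closure of C2 onto the C7 ketone, over relactonisation and over retro-Claisen cleavage: C2 carries the ring A arm, so an aldol product there has a quaternary carbon, cannot aromatise and can revert, whereas the Claisen product leaves the equilibrium as an aromatic, magnesium-chelated phenoxide. Chelation of the 1,3-dicarbonyl units by the magnesium ion holds the chain folded and favours acylation at carbon over oxygen. The butanoyl group of ring A could only close an eight-membered ring onto the ester, and the terminal methyl group is the least acidic site, so neither should compete. Because both arms sit on C3 and C5 of the pyranone before the ring exists, the placement of ring A and ring C on ring B is fixed by the precursor and not by the cyclisation.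

Step 14
Reactants: 21 1-[3-({3-acetyl-2,4,6-trihydroxy-5-[(4-methoxy-2,6-bis(methoxymethoxy)-3-methylphenyl)methyl]phenyl}methyl)-4-methoxy-2,6-bis(methoxymethoxy)-5-methylphenyl]butan-1-one
Product: 22 1-[3-({3-acetyl-5-[(2,6-dihydroxy-4-methoxy-3-methylphenyl)methyl]-2,4,6-trihydroxyphenyl}methyl)-2,6-dihydroxy-4-methoxy-5-methylphenyl]butan-1-one
Conditions: 3 M aq. HCl–MeOH (1:6), 45 °C, dilute
Reagents that add atoms: none
Why: Acid-catalysed acetal exchange of the four aryl MOM ethers with methanol, the one-carbon unit leaving as dimethoxymethane; the large excess of methanol should trap the oxocarbenium ion before it can attack the free position of ring C.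

Step 15
Reactants: 22 1-[3-({3-acetyl-5-[(2,6-dihydroxy-4-methoxy-3-methylphenyl)methyl]-2,4,6-trihydroxyphenyl}methyl)-2,6-dihydroxy-4-methoxy-5-methylphenyl]butan-1-one
Product: 23 1-[3-({3-acetyl-5-[(3-butanoyl-2,6-dihydroxy-4-methoxy-5-methylphenyl)methyl]-2,4,6-trihydroxyphenyl}methyl)-2,6-dihydroxy-4-methoxy-5-methylphenyl]butan-1-one
Conditions: butanoic anhydride (1.3 equiv), BF3·OEt2 (excess), 1,4-dioxane, 0 °C to rt; then MeOH–H2O, 40 °C
Reagents that add atoms: butanoic anhydride CCCC(=O)OC(=O)CCC
Why: Friedel–Crafts acylation at the only aromatic CH of 22, which sits on the only ring without an acyl group and is activated by an ortho hydroxyl, an ortho methoxyl and a para hydroxyl; any aryl butanoate formed is itself an acyl donor under BF3 (Fries manifold), so the acyl group should end on carbon, where boron chelation with the neighbouring hydroxyl makes the step irreversible, and the methanolic work-up frees the phenols.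

## Compound list

1 | 2-methylbenzene-1,3,5-triol (2,4,6-trihydroxytoluene) | Cc1c(O)cc(O)cc1O | starting material
2 | N,N-dimethyl-1-(2,4,6-trihydroxy-3-methylphenyl)methaniminium chloride | C[N+](C)=Cc1c(O)cc(O)c(C)c1O.[Cl-] | intermediate
3 | 2,4,6-trihydroxy-3-methylbenzaldehyde | O=Cc1c(O)cc(O)c(C)c1O | intermediate
4 | 2,6-dihydroxy-4-methoxy-3-methylbenzaldehyde | O=Cc1c(O)cc(OC)c(C)c1O | intermediate
5 | 4-methoxy-2,6-bis(methoxymethoxy)-3-methylbenzaldehyde (ring C aldehyde) | O=Cc1c(OCOC)cc(OC)c(C)c1OCOC | intermediate
6 | butanoyl chloride | CCCC(=O)Cl | starting material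
7 | 1-(2,4,6-trihydroxy-3-methylphenyl)butan-1-one | CCCC(=O)c1c(O)cc(O)c(C)c1O | intermediate
8 | 1-(2,6-dihydroxy-4-methoxy-3-methylphenyl)butan-1-one | CCCC(=O)c1c(O)cc(OC)c(C)c1O | intermediate
9 | 1-{3-[chloro(methoxy)methyl]-2,6-dihydroxy-4-methoxy-5-methylphenyl}butan-1-one (racemic) | CCCC(=O)c1c(O)c(C)c(OC)c(C(Cl)OC)c1O | intermediate
10 | 3-butanoyl-2,4-dihydroxy-6-methoxy-5-methylbenzaldehyde | CCCC(=O)c1c(O)c(C)c(OC)c(C=O)c1O | intermediate
11 | 3-butanoyl-6-methoxy-2,4-bis(methoxymethoxy)-5-methylbenzaldehyde (ring A aldehyde) | CCCC(=O)c1c(OCOC)c(C)c(OC)c(C=O)c1OCOC | intermediate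
12 | pentane-2,4-dione | CC(=O)CC(C)=O | starting material
13 | 3-{[4-methoxy-2,6-bis(methoxymethoxy)-3-methylphenyl]methylidene}pentane-2,4-dione | CC(=O)C(=Cc1c(OCOC)cc(OC)c(C)c1OCOC)C(C)=O | intermediate
14 | 3-{[4-methoxy-2,6-bis(methoxymethoxy)-3-methylphenyl]methyl}pentane-2,4-dione | CC(=O)C(Cc1c(OCOC)cc(OC)c(C)c1OCOC)C(C)=O | intermediate
15 | 4-{[4-methoxy-2,6-bis(methoxymethoxy)-3-methylphenyl]methyl}-3,5-dioxohexanoic acid (racemic at C4) | CC(=O)C(Cc1c(OCOC)cc(OC)c(C)c1OCOC)C(=O)CC(=O)O | intermediate
16 | 4-hydroxy-5-{[4-methoxy-2,6-bis(methoxymethoxy)-3-methylphenyl]methyl}-6-methyl-2H-pyran-2-one | CC1=C(Cc2c(OCOC)cc(OC)c(C)c2OCOC)C(O)=CC(=O)O1 | intermediate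
17 | 4-hydroxy-5-{[4-methoxy-2,6-bis(methoxymethoxy)-3-methylphenyl]methyl}-6-(2-oxopropyl)-2H-pyran-2-one | CC(=O)CC1=C(Cc2c(OCOC)cc(OC)c(C)c2OCOC)C(O)=CC(=O)O1 | intermediate
18 | 3-{[3-butanoyl-6-methoxy-2,4-bis(methoxymethoxy)-5-methylphenyl]methylidene}-5-{[4-methoxy-2,6-bis(methoxymethoxy)-3-methylphenyl]methyl}-6-(2-oxopropyl)-2H-pyran-2,4(3H)-dione (double-bond geometry not defined) | CCCC(=O)c1c(OCOC)c(C)c(OC)c(C=C2C(=O)OC(CC(C)=O)=C(Cc3c(OCOC)cc(OC)c(C)c3OCOC)C2=O)c1OCOC | intermediate
19 | 3-{[3-butanoyl-6-methoxy-2,4-bis(methoxymethoxy)-5-methylphenyl]methyl}-4-hydroxy-5-{[4-methoxy-2,6-bis(methoxymethoxy)-3-methylphenyl]methyl}-6-(2-oxopropyl)-2H-pyran-2-one | CCCC(=O)c1c(OCOC)c(C)c(OC)c(CC2=C(O)C(Cc3c(OCOC)c(C)c(OC)cc3OCOC)=C(CC(C)=O)OC2=O)c1OCOC | intermediate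
20 | methyl 2-{[3-butanoyl-6-methoxy-2,4-bis(methoxymethoxy)-5-methylphenyl]methyl}-4-{[4-methoxy-2,6-bis(methoxymethoxy)-3-methylphenyl]methyl}-3,5,7-trioxooctanoate (mixture of diastereomers and enol forms, present as magnesium chelate) | COC(=O)C(Cc1c(OC)c(C)c(OCOC)c(C(=O)CCC)c1OCOC)C(=O)C(Cc1c(OCOC)cc(OC)c(C)c1OCOC)C(=O)CC(C)=O | intermediate
21 | 1-[3-({3-acetyl-2,4,6-trihydroxy-5-[(4-methoxy-2,6-bis(methoxymethoxy)-3-methylphenyl)methyl]phenyl}methyl)-4-methoxy-2,6-bis(methoxymethoxy)-5-methylphenyl]butan-1-one | CCCC(=O)c1c(OCOC)c(C)c(OC)c(Cc2c(O)c(Cc3c(OCOC)c(C)c(OC)cc3OCOC)c(O)c(C(C)=O)c2O)c1OCOC | intermediate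
22 | 1-[3-({3-acetyl-5-[(2,6-dihydroxy-4-methoxy-3-methylphenyl)methyl]-2,4,6-trihydroxyphenyl}methyl)-2,6-dihydroxy-4-methoxy-5-methylphenyl]butan-1-one | CCCC(=O)c1c(O)c(C)c(OC)c(Cc2c(O)c(Cc3c(O)c(C)c(OC)cc3O)c(O)c(C(C)=O)c2O)c1O | intermediate
23 | 1-[3-({3-acetyl-5-[(3-butanoyl-2,6-dihydroxy-4-methoxy-5-methylphenyl)methyl]-2,4,6-trihydroxyphenyl}methyl)-2,6-dihydroxy-4-methoxy-5-methylphenyl]butan-1-one (no stereocentre) | CCCC(=O)c1c(O)c(C)c(OC)c(Cc2c(O)c(Cc3c(O)c(C)c(OC)c(C(=O)CCC)c3O)c(O)c(C(C)=O)c2O)c1O | target

## Step count and least certain steps

Total step count: 15. Longest linear sequence: 11 steps (steps 1, 2, 3, 8, 9, 10, 11, 12, 13, 14 and 15, from 1 to 23). The ring A branch (steps 4 to 7) joins at step 12.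

**Step 13 (key step).** The most likely failure is diversion of the ring-opened chain: aldol closure of C2 onto the C7 ketone followed by dehydration, retro-Claisen cleavage of the triketone by methoxide, or relactonisation on work-up. The cause would be the two arms on C2 and C4, which crowd the folded conformer needed for attack of C6 on the ester.

The fallback closes ring B before the second arm is attached. It sets out from 17 and 8 and comes back to the route at 22. Pyranone 17 has an unsubstituted ester α-carbon and is close to the parent case of the known ring transformation. Treated with Mg(OMe)2 in refluxing MeOH it should give the mono-benzylated triol 1-(2,4,6-trihydroxy-3-{[4-methoxy-2,6-bis(methoxymethoxy)-3-methylphenyl]methyl}phenyl)ethan-1-one F1. Separately, 8 is aminomethylated at its only free ring position with Me2N=CH2+ I− (Mannich reaction, CH2Cl2, rt) to give 1-{3-[(dimethylamino)methyl]-2,6-dihydroxy-4-methoxy-5-methylphenyl}butan-1-one F2. Heating F1 with F2 in 1,4-dioxane at 100 °C should expel dimethylamine and generate the ortho-quinone methide of ring A, which is captured by the one free carbon of ring B. This gives 1-[3-({3-acetyl-2,4,6-trihydroxy-5-[(4-methoxy-2,6-bis(methoxymethoxy)-3-methylphenyl)methyl]phenyl}methyl)-2,6-dihydroxy-4-methoxy-5-methylphenyl]butan-1-one F3. The ether-protected ring C is much less nucleophilic than the free triol ring and should not compete. Acid (HCl, MeOH, 45 °C) removes the two MOM groups of F3 and gives 22, from which step 15 follows.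

**Step 15.** Two processes threaten this step: O-acylation spread over several phenols, and acid-promoted cleavage or migration of a methylene bridge. The latter would start by ipso protonation of the electron-rich ring C and loss of the ring B benzyl cation as an ortho-quinone methide, under the Lewis acid and the HF it releases.

The fallback is a Houben–Hoesch acylation, setting out from 22 and coming back at 23. Butanenitrile, ZnCl2 and HCl gas in Et2O–1,4-dioxane at 0 °C should give the ketiminium salt 1-[3-({3-acetyl-5-[(3-butanimidoyl-2,6-dihydroxy-4-methoxy-5-methylphenyl)methyl]-2,4,6-trihydroxyphenyl}methyl)-2,6-dihydroxy-4-methoxy-5-methylphenyl]butan-1-one hydrochloride F4. A nitrilium electrophile cannot leave an O-acyl group behind, the reaction runs cold, and the salt is expected to separate from the acidic medium. Hydrolysis of F4 (H2O, 60 °C) gives 23.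

**Step 12.** The likely failures are Michael addition of a second pyranone to the alkylidene intermediate 18 faster than hydride transfer, condensation at the side-chain methylene instead of C3, and slow condensation of the di-ortho-substituted aldehyde.

The fallback traps the alkylidene with a thiol instead of a hydride. It sets out from 17 and 11 and comes back at 19. Condensation in the presence of PhSH (piperidinium acetate cat., EtOH, rt) should give the sulfide 3-{[3-butanoyl-6-methoxy-2,4-bis(methoxymethoxy)-5-methylphenyl](phenylsulfanyl)methyl}-4-hydroxy-5-{[4-methoxy-2,6-bis(methoxymethoxy)-3-methylphenyl]methyl}-6-(2-oxopropyl)-2H-pyran-2-one F5 (racemic). The fast, reversible thiol addition keeps the alkylidene concentration low and so suppresses the bis-adduct. Radical reduction of the benzylic C–S bond of F5 (Bu3SnH, AIBN, toluene, 80 °C) then gives 19. It does not cure a slow condensation, which would call for a longer reaction time at this stage.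

**Step 11.** The likely failures are proton transfer from the acyl donor to the dianion (enolisation of the amide instead of addition), acylation at the 4-oxygen, and incomplete metalation of the 6-methyl group next to the bulky C5 arm.

The fallback replaces acylation by aldol addition and oxidation. It sets out from 16 and comes back at 17. The dianion of 16 (LiN(i-Pr)2, 2.2 equiv, THF, −78 °C) is quenched with acetaldehyde, a far better electrophile, to give 4-hydroxy-6-(2-hydroxypropyl)-5-{[4-methoxy-2,6-bis(methoxymethoxy)-3-methylphenyl]methyl}-2H-pyran-2-one F6 (racemic). The alkoxide formed is not an acid towards remaining dianion. Oxidation of the secondary alcohol of F6 (Dess–Martin periodinane, NaHCO3, CH2Cl2, rt) gives 17.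

## Further compounds

F1 | step 13 | 1-(2,4,6-trihydroxy-3-{[4-methoxy-2,6-bis(methoxymethoxy)-3-methylphenyl]methyl}phenyl)ethan-1-one | CC(=O)c1c(O)cc(O)c(Cc2c(OCOC)cc(OC)c(C)c2OCOC)c1O
F2 | step 13 | 1-{3-[(dimethylamino)methyl]-2,6-dihydroxy-4-methoxy-5-methylphenyl}butan-1-one | CCCC(=O)c1c(O)c(C)c(OC)c(CN(C)C)c1O
F3 | step 13 | 1-[3-({3-acetyl-2,4,6-trihydroxy-5-[(4-methoxy-2,6-bis(methoxymethoxy)-3-methylphenyl)methyl]phenyl}methyl)-2,6-dihydroxy-4-methoxy-5-methylphenyl]butan-1-one | CCCC(=O)c1c(O)c(C)c(OC)c(Cc2c(O)c(Cc3c(OCOC)c(C)c(OC)cc3OCOC)c(O)c(C(C)=O)c2O)c1O
F4 | step 15 | 1-[3-({3-acetyl-5-[(3-butanimidoyl-2,6-dihydroxy-4-methoxy-5-methylphenyl)methyl]-2,4,6-trihydroxyphenyl}methyl)-2,6-dihydroxy-4-methoxy-5-methylphenyl]butan-1-one hydrochloride | CCCC(=[NH2+])c1c(O)c(Cc2c(O)c(Cc3c(O)c(C(=O)CCC)c(O)c(C)c3OC)c(O)c(C(C)=O)c2O)c(O)c(C)c1OC.[Cl-]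
F5 | step 12 | 3-{[3-butanoyl-6-methoxy-2,4-bis(methoxymethoxy)-5-methylphenyl](phenylsulfanyl)methyl}-4-hydroxy-5-{[4-methoxy-2,6-bis(methoxymethoxy)-3-methylphenyl]methyl}-6-(2-oxopropyl)-2H-pyran-2-one (racemic) | CCCC(=O)c1c(OCOC)c(C)c(OC)c(C(Sc2ccccc2)C2=C(O)C(Cc3c(OCOC)c(C)c(OC)cc3OCOC)=C(CC(C)=O)OC2=O)c1OCOC
F6 | step 11 | 4-hydroxy-6-(2-hydroxypropyl)-5-{[4-methoxy-2,6-bis(methoxymethoxy)-3-methylphenyl]methyl}-2H-pyran-2-one (racemic) | CC(O)CC1=C(Cc2c(OCOC)cc(OC)c(C)c2OCOC)C(O)=CC(=O)O1
A1 | alternative 1 | benzannulation product: trimer whose ring A has a free hydroxyl between the methyl- and bridge-bearing carbons, a triisopropylsilyl ether, a free CH and a tert-butyl ether | CCCC(=O)c1c(OC)c(C)c(OCOC)c(Cc2c(OCOC)c(Cc3c(O)c(C)c(O[Si](C(C)C)(C(C)C)C(C)C)cc3OC(C)(C)C)c(OCOC)c(C(C)=O)c2OCOC)c1OCOC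
A2 | alternative 1 | 3-tert-butoxy-4-(arylmethyl)cyclobut-2-en-1-one carrying the ring B–ring C part (racemic) | CCCC(=O)c1c(OC)c(C)c(OCOC)c(Cc2c(OCOC)c(CC3C(=O)C=C3OC(C)(C)C)c(OCOC)c(C(C)=O)c2OCOC)c1OCOC
A3 | alternative 1 | triisopropyl(prop-1-ynyloxy)silane | CC#CO[Si](C(C)C)(C(C)C)C(C)C
A4 | alternative 2 | heptabenzyl ether of the trimer lacking the ring C butanoyl group | CCCC(=O)c1c(OCc2ccccc2)c(C)c(OC)c(Cc3c(OCc4ccccc4)c(Cc5c(OCc6ccccc6)c(C)c(OC)cc5OCc7ccccc7)c(OCc8ccccc8)c(C(C)=O)c3OCc9ccccc9)c1OCc2ccccc2
A5 | alternative 2 | 2,4,6-trifluoro ring B precursor with tetrabenzylated outer rings | CCCC(=O)c1c(OCc2ccccc2)c(C)c(OC)c(Cc3c(F)c(Cc5c(OCc6ccccc6)c(C)c(OC)cc5OCc7ccccc7)c(F)c(C(C)=O)c3F)c1OCc2ccccc2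
A6 | alternative 3 | the target as its penta-MOM ether on ring B and ring C | CCCC(=O)c1c(O)c(C)c(OC)c(Cc2c(OCOC)c(Cc3c(OCOC)c(C)c(OC)c(C(=O)CCC)c3OCOC)c(OCOC)c(C(C)=O)c2OCOC)c1O
A7 | alternative 3 | 4-methoxy-5-methyl-6-(2-oxopentyl)-2H-pyran-2-one carrying the MOM-protected ring B–ring C part as an arylmethyl group on C3 | CCCC(=O)CC1=C(C)C(OC)=C(Cc2c(OCOC)c(Cc3c(OCOC)c(C)c(OC)c(C(=O)CCC)c3OCOC)c(OCOC)c(C(C)=O)c2OCOC)C(=O)O1
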